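4 questions are put to the flask below, and I reckon 2 of them from the runs, through how much gas gets into solution.

all flasks: gas phase 12 mM (held); catalyst 1.6 mM
- gamma: substrate 0.11 M; run made earlier
- delta: substrate 0.24 M; run made earlier
- flask: substrate 0.16 M; time 8.0 h

- gamma (time / h: target / %): 0.500: 2; 0.833: 7; 1.33: 1; 2.50: 10; 4.00: 17; 6.00: 26
- delta (time / h: target / %): 0.417: 6; 1.33: 4; 2.50: 5; 4.00: 9; 5.00: 12; 6.00: 20

(scatter of a reading: 2 percentage points)

1. the target standing at 8.0 h, as a percentage of the substrate charged
2. concentration of dissolved gas in solution at 50 min, in percent of saturation
3. the change that raises the amount of target at 8.0 h, in percent of the substrate charged most ("none" if none brings more than 2 percentage points) (green / red / violet / none)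
4. amount of target at 8.0 h, in percent of the substrate charged, after green

- green: doubling the saturation concentration of gas phase, all else as stated
- red: doubling the transfer coefficient of the gas phase, all else as stated
- violet: doubling the amount of catalyst, all else as stated

- the numbers in the tables scatter by 2 percentage points (one standard deviation)
- at the start none of the gas phase is in solution

My reckoning treats dissolved gas as steady (a quasi-steady state). Its level sits where the inflow, which grows with the shortfall below saturation, equals the use, which grows with [substrate] times [dissolved gas]. With saturation and catalyst held, the inverse of the target's pace is then a constant plus a term in the inverse of [substrate]. To damp the scatter, count the pace from the start, taking the 4.00 h and 6.00 h readings together: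

- gamma: [substrate] 0.11 M, target 17% and 26%, pace 4.73 mM h⁻¹
- delta: [substrate] 0.24 M, target 9% and 20%, pace 6.96 mM h⁻¹

Down the first column [substrate] grows 2.18 times, but down the last the pace grows 1.47 times, which I read as the gas inflow holding it back. The line through both rows, run out to endless substrate, gives the gas ceiling, the pace of target when gas is used as fast as it can enter: 11.6 mM h⁻¹. With a scatter of 2 percentage points on each reading, this is a rough reading.

At 0.16 M the same line gives 5.80 mM h⁻¹, half of the ceiling. So I expect dissolved gas near 49.9% of saturation at 50 min, and about 29.0% target at 8.0 h. Gas saturation and catalyst were the same in both runs, so I give no reckoning for the changes.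

The forecast says 27% (22% to 33%), 45%, green and 45%, noting that “The gas order is assumed, not measured”.

The flask gives 29.5% target and 31.6% of saturation; violet is best, gaining 16 points against 13 points for green and 6.8 points for red, and green gives 42.1%.

    gas phase ⇌ dissolved gas, rate k1*(csat - [dissolved gas]) (kL = 0.0330 min⁻¹)
    substrate + dissolved gas + catalyst → catalyst + target (k = 130 M⁻² min⁻¹)
    substrate + dissolved gas → uncatalysed product (k = 0.260 M⁻¹ min⁻¹)

Between 4.00 h and 8.0 h this flask made target at 5.34 mM h⁻¹, near the reckoned 5.80 mM h⁻¹, while its gas at 50 min stood lower than reckoned. For the neighbour charged with 0.040 M of substrate, the same ceiling gives 2.32 mM h⁻¹, so 46.4% target at 8.0 h. That neighbour holds 38.7% target and 48.4% uncatalysed product, with 13% of its substrate left.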